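The numbers are assumed; what happens was integrated by code.

Reckon what the partner can buy, then read the yields from that bill.

starting material 0.20 M (fed, over 20 s); partner 0.220 M; protic impurity 0.0400 M; time 10 h; the fed solution adds 0.25 times the starting volume

    starting material + 2 partner → side product (k1 = 0.772 L² mol⁻² min⁻¹)
    starting material + partner → target (k2 = 0.367 L mol⁻¹ min⁻¹)
    partner + protic impurity → quenched reagent (k3 = 9.96 L mol⁻¹ min⁻¹)

- which holds at 10 h: what has brought the reaction to rest, or that it has not come to rest (the partner has run out first / it is still moving / all of the starting material has reacted)
- the target standing at 10 h, as a percentage of the starting material charged
- the side product standing at 10 h, as a percentage of the starting material charged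

- a doubled species enters its step squared and goes two at a time
- charges are per starting volume, the dose included; the dosed solution carries all of it
- the reaction counts as stopped when no species that holds the starting material changes by six tenths of a point or more over the second half of the time
- run time (flask): 10 h

Treat the dose as instantaneous, since the slow addition makes no difference. Let the protic impurity take its partner first, because 9.96 L mol⁻¹ min⁻¹ stands far above 0.367 L mol⁻¹ min⁻¹. After dilution by the feed, that leaves 0.144 M of partner for 0.160 M of starting material.

Each target costs one partner and each side product two. Side product forms per target at the ratio s·c(partner), where s = k1/k2 = 2.10 L mol⁻¹, a selectivity factor. Replace the falling c(partner) by its mean, 0.0720 M. That gives 0.151 side product per target, so a target costs 1.30 partner, and the partner buys 69.1% target.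

The weak link is that mean, so integrate the cost over the falling partner instead. This gives 0.113 M of target. The partner price, partner spent per target standing at the end, is then 1.28, cheaper than the mean made it. I commit to 70.6% target and 9.82% side product.

That leaves 0.0317 M of starting material, so partner is the limiting reagent. Against that remainder the partner's last traces decay with time constant 85.9 min. Treated as a second-order pair, this leaves about 8.69 × 10⁻⁴ M at half time, worth 0.543% of the starting material, under the 0.6-point mark. So I expect rest.

The forecast says the partner has run out first, with 70% target and 10% side product, on the grounds that “the partner is limiting”.

The simulation gives the partner has run out first, with 0.011% of the partner left, 70.1% target and 9.95% side product.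

In the flask, 0.226 h sees half of the target's turnover done, and at 0.226 h starting material goes to target 7.5 times as fast as to side product, with half-lives of 0.50 h against 3.7 h. That ratio is a cost of 1.27 partner per target at that moment, beside the partner price of 1.28. In the neighbour flask with 0.50 M of starting material and the same partner, that price buys 28.1% target. That neighbour flask stands at 27.9% target and 4.06% side product, with 0% of its partner left.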